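The earlier runs and the new flask are calculated for substances that don't exist; the scatter is artificial.

3 questions are put to this flask, and one molecule of right-handed substrate leads to them.

| flask | left-handed substrate | right-handed substrate | partner | remark | time |
|---|---|---|---|---|---|
| dusk | 0.034 M | 0.034 M | 0.20 M | run made earlier |  |
| autumn | 0.075 M | 0.075 M | 0.20 M | run made earlier |  |
| spring | 0.050 M | 0.050 M | 0.30 M | run made earlier |  |
| flask | 0.050 M | 0.050 M | 0.200 M |  | 25 min |

| run | time / min | left-handed product / % | right-handed product / % | left-handed substrate / % |
|---|---|---|---|---|
| dusk | 5.00 | 55.5 | 2.1 | 2.2 |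
| dusk | 10.0 | 61.4 | 4.6 | 3.7 |
| dusk | 15.0 | 67.3 | 7.5 | 1.4 |
| dusk | 20.0 | 72.3 | 5.9 | 2.3 |
| dusk | 25.0 | 74.3 | 8.5 | 2.0 |
| autumn | 5.00 | 53.8 | 3.9 | 3.3 |
| autumn | 10.0 | 61.7 | 4.0 | 0.9 |
| autumn | 15.0 | 66.4 | 5.6 | 2.0 |
| autumn | 20.0 | 71.8 | 5.8 | 2.4 |
| autumn | 25.0 | 74.9 | 4.0 | 3.0 |
| spring | 5.00 | 57.1 | 3.6 | 0.9 |
| spring | 10.0 | 63.4 | 6.6 | 1.5 |
| spring | 15.0 | 67.5 | 9.8 | 0 |
| spring | 20.0 | 71.6 | 9.5 | 0 |
| spring | 25.0 | 75.6 | 12.1 | 2.5 |

(each reading ± 1 percentage point)

- partner is single-handed; left-handed substrate and right-handed substrate are mirror images of each other, charged as a racemate, each of them at the stated concentration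
- the earlier runs were read with a standard deviation of 1 percentage point
- an excess is the difference of the two amounts in percent of their sum
- an excess is below zero if the other one leads
- the handed part of partner does not stay in what it makes, so the products of the two hands are mirror images too

* left-handed product and right-handed product together, in percent of the left-handed substrate and right-handed substrate charged together, at 25 min
* excess of left-handed product over right-handed product in the product at 25 min
* whether the exchange between left-handed substrate and right-handed substrate keeps pace with the reaction: how far the product's excess at 25 min gets from its value without exchange to its value with instant exchange (above 80 % keeps pace, below 20 % hardly takes part, else lags behind)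

In the runs, left-handed substrate reads low from the first reading on, 2.2 % in the dusk run, so partner captures it promptly. A right-handed molecule then meets a fork. It reacts directly to right-handed product, or it crosses to left-handed substrate and ends as left-handed product (dynamic kinetic resolution). Left-handed product and left-handed substrate together, beyond the left-handed share of the charge, are therefore crossed material.

The dusk and autumn runs share this flask's partner charge. Between 10.0 min and 25.0 min their left-handed product climbs by 13 percentage points on average, while the uncounted balance, right-handed substrate, averages 24.3 %. That reads as a crossing constant of 0.0359 min⁻¹, or a crossing half-life of 19.3 min: the time for crossing alone to halve a pool of right-handed substrate.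

By 25 min, the readings of those runs put 18.7 % of the departed molecules on the direct branch. Both exits together are then reckoned to leave 16.6 % right-handed substrate in this flask. With the left-handed substrate read in the dusk run and the autumn run, this reckoning gives y of 80.9 % and an excess of 84.5 %. With that much uncrossed, it also expects the exchange to lag behind.

The forecast says 81.3 %, 84 % and lags behind, holding that “The exchange is therefore first order”. Its excess lies slightly below this reckoning's.

The flask gives 82.5 %, 82.5 % and lags behind, 54 % of the way to the excess with instant exchange, so the forecast stands.

    partner → decomposed reagent (k = 0.0270 min⁻¹)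
    left-handed substrate ⇌ right-handed substrate (k = 0.0400 min⁻¹)
    partner + left-handed substrate → left-handed product (k = 7.90 M⁻¹ min⁻¹)
    partner → decomposition product (k = 3.60 × 10⁻⁴ min⁻¹)
    partner + right-handed substrate → right-handed product (k = 0.0930 M⁻¹ min⁻¹)

At 1.00 min in this flask, capture gives left-handed substrate a half-life of 0.56 min, far shorter than the crossing half-life of 19.3 min read from the runs. At 25 min the flask holds 75.3 % left-handed product beside 16.1 % right-handed substrate.

In a neighbour flask with 0.050 M partner, 0.54 % of the partner remains at 25 min. The half-life read from the runs, 19.3 min, carried there as an estimate, puts the gap between the substrates at 7.2 points, if the gap is taken as wide as the left-handed product, opened at the start and shrinking by crossing both ways. The neighbour flask gives 8.4 points, with y 44.4 % and excess 96.2 %.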